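The charge is mostly J: 90.9% of what enters the flask, against 9.09% for E. The course of X can therefore be reckoned on J, with fed E as a correction.

the same everywhere: J 2.8 M; L 140 mM

| run | E | remark | time |
|---|---|---|---|
| theta | 0.28 M (fed, over 10 min) | the very flask that is asked about, followed so far |  |
| gamma | 0.42 M (fed, over 10 min) | run made earlier |  |
| flask | 0.280 M (fed, over 10 min) |  | 10 min |

theta run (percent of the J and E together charged)

| time / s | X / % | J / % |
|---|---|---|
| 15.0 | 5.6 | 84.5 |
| 30.0 | 10.4 | 76.1 |
| 50.0 | 16.7 | 68.4 |
| 60.0 | 19.0 | 65.3 |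
| 80.0 | 24.9 | 59.0 |
| 90.0 | 26.9 | 55.8 |
| 120 | 33.5 | 47.6 |

gamma run (percent of the J and E together charged)

| time / min | X / % | J / % |
|---|---|---|
| 0.500 | 10.0 | 73.8 |
| 1.50 | 25.6 | 53.7 |
| 3.00 | 40.9 | 33.9 |
| 4.00 | 47.5 | 25.4 |
| 6.00 | 56.2 | 14.8 |
| 8.00 | 59.9 | 8.2 |
| 10.0 | 63.8 | 6.5 |

(scatter of a reading: 0.5 percentage points)

- the analysis behind the earlier runs scatters by 0.5 percentage points, standard deviation
- on the list of suspects stand: L + E -> L + Q; L -> G; J <-> E; J + L -> L + X

* amount of X in percent of the J and E together charged, at 1.0 min, 4.0 min and 10 min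

At 120 s, theta has lost J down to 47.6% and holds 33.5% of X. That gives s = 0.774, the X formed per J lost, a selectivity read from the readings.

Two extreme flasks frame the reckoning at 10 min. Gamma starts with the same cJ and cL and reads 6.5% of J at that time; on this flask's charge that is 6.80%, which the reckoning takes as this flask's J. In the first extreme, none of the fed E goes on to X, so X is s times the J lost, 65.1%. In the second, the whole fed E passes through J to X at the same s, and X stands at 72.1%.

Gamma tells between them. With its larger E feed it reads s = 0.793 at 10.0 min, while the second extreme calls for 0.899. The flask therefore lies nearer the first extreme, and that is the reckoning to hold to. The same s on theta's J at 1 min and on gamma's scaled J at 4.00 min gives 19.8% and 49.8%.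

The forecast gives 19.4%, 49.7% and 65%, holding that “The flask is simply theta continued”. The flask gives 19.7%, 49.6% and 64.9%.

    L + E → L + Q (k = 0.580 L mol⁻¹ s⁻¹)
    L → G (k = 8.20 × 10⁻⁴ s⁻¹)
    J ⇌ E (K = 0.250, k = 0.00130 s⁻¹)
    J + L → L + X (k = 0.0310 L mol⁻¹ s⁻¹)

At 1.93 min, J in the flask is used 3.0 times as fast by J + L → L + X as by the forward step J → E. By 10.0 min the catalyst stands at 61.1% L and 38.9% G, and the half-life of J by the forward step alone is 8.9 min. The flask then keeps 6.5% of its charged J, and s on the J lost gives 65.8% of X against 64.9%. With half the J and the other amounts as they are, s and the same left share of J give 60.2%, and that flask stands at 59.8%.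

All runs are calculated with made-up constants, and the scatter is random.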